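All runs are simulated for substances that don't exist; scatter was added.

The chemist at this flask asks how the rate of making product answers to the spent carrier charged, though no run varies that charge.

| setting | east | north-west | flask |
|---|---|---|---|
| starting material | 0.010 M | 0.010 M | 0.010 M |
| salt in the second phase | 0.53 equiv | 0.79 equiv | 1.05 equiv |
| spent carrier | 1.3 mol% | 1.3 mol% | 1.3 mol% |
| remark | run made earlier | run made earlier |  |
| volume of the second phase over the first |  |  | 1.0 |

| east: time / h | east: product / % | north-west: time / h | north-west: product / % |
|---|---|---|---|
| 8.00 | 19 | 3.00 | 14 |
| 15.0 | 27 | 10.0 | 28 |
| 25.0 | 29 | 15.0 | 28 |
| 30.0 | 34 | 25.0 | 35 |
| 40.0 | 36 | 40.0 | 35 |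
| 50.0 | 36 | 50.0 | 36 |

(standard deviation of a reading: 2 percentage points)

1. apparent order in spent carrier when 10% of the starting material are converted (percent change of the rate of making product for one percent more spent carrier charged)

- charges count per volume of the first phase; a concentration in a rate is the amount of a species over the volume of its own phase; every rate counts per litre of the first phase
- the earlier runs hold the two phases in the same ratio of volumes as the flask asked about
- what has gone from starting material into another species counts as reacted, even if it can come back
- no earlier run changes the charge of spent carrier; that part of a forecast is a guess

We take the carrier's turnover as fast, so that its forms keep a ratio independent of the charge and the rate follows the surviving carrier. The order n then differs from one by however the surviving fraction shifts with the charge.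

Both runs read 36% at 50.0 h, and we take that reading as a plateau x∞. If each carrier gives a fixed number of turnovers, the surviving fraction falls linearly with product and reaches zero at x∞, and at conversion x

n = x∞/(x∞ − x) = 1.38

which, with the scatter of that reading, is our bound from above.

If carrier instead dies in pairs and the conversion is product throughout, the surviving fraction is exp(−p/L) at product p, whatever the charge, and n is one. Here L, the loss length, is the product made per e-fold of carrier lost. We read it from the north-west run's early slope against ln t:

L = 11.6%

Now let a share s of the conversion be product, the rest going on a clock of its own. More carrier raises s, and

n = 1/(1 + s(1 − s) x/L)

The factor s(1 − s) stays below one, so in this reckoning n stays above 0.538. But the ceiling of that factor is a quarter, which with L as read tightens our bound from below to 0.823.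

The forecast, 1.3, argues that “more carrier means a larger surviving fraction”, and it stands inside this bracket, near the top.

The simulation gives 0.85, inside the bracket, near the bottom.

    spent carrier + salt in the second phase ⇌ fresh carrier + spent salt in the second phase (K = 1.10, k = 0.500 /M/s)
    starting material + fresh carrier → product + spent carrier (k = 0.550 /M/s)
    2 fresh carrier → spent catalyst (k = 3.30 /M/s)
    starting material ⇌ dormant form (K = 1.60, k = 1.80 × 10⁻⁵ /s)

In the flask at 4.00 h, product stands at 19.1%, with spent and fresh carrier at 13.3% and 12.8% of the catalyst charged, so the loss length there is 14.2%. At 4.74 h in the flask, fresh carrier is used 33 times as fast by the step that makes product as by the step that makes spent catalyst.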